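## Structural features

28 is a labdane-type diterpenoid. Ring A (C1–C5 and C10, gem-dimethyl at C4) and ring B (C5–C10) share the C5–C10 bond, and a five-carbon chain (C11–C15, methyl C16 on C13, acetate on C15) is attached to C9. The decalin is cis-fused: H5 and the angular methyl C20 stand on the same face (called α below), as do H9 and the tertiary hydroxyl on C8, so the C9 chain and methyl C17 are β. C5, C10, C9 and C8 are four contiguous stereocentres, C10 quaternary and C8 a fully substituted carbinol; the fifth, C13, is insulated from the rings by two methylene groups and cannot be induced from them. The fragile groups are the tertiary alcohol, which ionises and dehydrates under acid, and the primary acetate, which does not survive hydride, organometallic or strongly basic reagents. The real difficulty is the quaternary C10 cis to H5 with C9 beside it, together with the syn pair H9/OH8 on the face of C20. The key step exploits the fact that C5, with its hydrogen and its bond to C4, is the isopropenyl-bearing stereocentre of 1, that the ring CH2 next to it can become C10, and that the ketone carbon and the methyl-bearing alkene carbon of 1 are C9 and C8 (with C17). With a two-carbon acyl arm (C1, C2) on C10 cis to the isopropenyl group, the isopropenyl CH2 is C3, one C2–C3 bond closes ring A, and the resulting C2 ketone with its C3=C4 double bond is the handle for the second methyl on C4.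

## Logic of the disconnections

28 to 27: the O–acyl bond at C15 is cut first, because the acetate is the group least tolerant of everything that precedes it. The gain is a diol that can be carried without ester chemistry. The forward step must acylate a primary hydroxyl and leave the tertiary C8 hydroxyl alone.

27 to 26: the O–CH2Ph bond is cut. A benzyl ether on O15 survives organolithium, cuprate, hot alkali and borane, which a silyl ether would not all do. The forward step is a neutral hydrogenolysis, possible only because no alkene is left at that stage.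

26 to 24: the C8–O and C9–H bonds, both on the α face, are cut together. Two adjacent stereocentres collapse into the flat tetrasubstituted C8=C9 alkene. The forward step must add H and OH syn, put the heteroatom on C8 and choose the face of C20 and H5.

24 to 22 to 20: the C2 methylene is traced to a ketone and one C4–CH3 bond is cut. This turns the gem-dimethyl carbon into the β-carbon of a C3=C4–C2=O enone. The demands are a conjugate addition at a β,β-disubstituted enone and a deoxygenation that tolerates the alkene and the ether.

20 to 12 plus 17: the C9–C11 bond is cut between an sp2 and an sp3 carbon. The molecule falls into a bicyclic half and a chain half that carries C13 in finished form. The forward cross-coupling must work at a tetrasubstituted, neopentyl-flanked enol triflate in the presence of an enone.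

12 to 11: the C2–C3 bond is cut and ring A opens. The bicycle becomes a monocyclic acid chloride whose two stereocentres are both already in place. The forward step needs an acylium ion that is attacked by the isopropenyl CH2 only, and an acyl arm cis to that alkene.

11 to 10 to 8 to 6: the C–Cl bond, the tert-butyl ester and the O–S bond of the enol triflate are traced back in turn. The triflate comes from the enolate that conjugate reduction of the enone in 6 provides regiospecifically. The demands are an ester cleavage that does not protonate the isopropenyl group and an enolate trap faster than attack on the ester arm.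

6 to 4 to 1 plus 2: the C10–C20 bond and then the C10–C1 bond are cut. The order matters, since the second electrophile enters anti to the isopropenyl group and must therefore be the methyl group. The forward steps need two regioselective enolisations, the second in the presence of an ester.

17 to 16 to 15 to 14 to 13: the C–I bond and the O-benzyl bond are traced to a half-ester whose two ends are already differentiated. The acid end becomes C15 and the ester end C11, which gives C13 the right configuration without any asymmetric step. The demand is chemoselective reduction of the acid before the ester.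

## Other disconnections considered

Alternative 1: The cut is C9–C10, paid for by a C2–C7 bond that exists only in the precursor. In the forward sense KH (with 18-crown-6) deprotonates the bicyclo[2.2.2]octenol A2, the alkoxide undergoes the anionic oxy-Cope shift through the boat geometry the cage enforces, and Me3SiCl caps the C7 enolate to give A1. A2 would come from addition of the alkenyllithium A4 to the ketone A3 on its alkene-side face. In its favour: one stereospecific pericyclic step makes quaternary C10, C9 and the cis ring fusion and brings in the whole chain including C13. On this point it is better than the chosen plan, which needs a separate coupling and a face-selective hydroboration for C9. Against it here: A1 has its oxygen on C7 and an extra C1=C2 alkene. C8 would still have to be hydroxylated (for instance by peracid oxidation of the silyl enol ether, again under substrate control), C7 deoxygenated next to a tertiary carbinol, and the alkene hydrogenated. A3 maps onto no chiral-pool compound and would need an asymmetric cycloaddition or a resolution, and A4 needs a geometrically pure trisubstituted alkenyl metal. Mechanistically the two plans are equally well founded; structurally the alternative sets more stereocentres at once; in step economy it is the longer route.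

Alternative 2: The cuts are C9–C10 and C1–C9, the second being a bond that must later be broken again. In the forward sense Rh2(OAc)4 decomposes the diazoketone A6 and the C9 carbenoid adds to C1=C10 from the face on which the tether sits at C5, closing ring B and a cyclopropane to give A5. In its favour: the cis-fused core with quaternary C10 is reached in very few steps, the cycloaddition is stereospecific, and the ketone ends on C8, the carbon that must carry the carbinol. On the position of the oxygen it is the equal of the chosen plan, and in steps to the bicyclic core it is better. Against it here: three stereochemical decisions remain after the key step. The cyclopropane must be cleaved reductively at C1–C9 and not C9–C10. The hindered C8 enolate must be alkylated at C9, next to C10, with an electrophile such as 17. A methyl nucleophile must then add to the C8 ketone from the β face, cis to the new chain, which is the face normally avoided. A6 would also have to be secured as a single enantiomer. The chosen plan is longer to the core but attaches the chain by cross-coupling and sets C8 and C9 in one syn addition, so its stereochemical risk sits in one step instead of three.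

Alternative 3: The cuts are C5–C10 and C8–C9, ring B being assembled by a [4+2] cycloaddition. In the forward sense the aminosiloxydiene A9 adds to the (E)-enal A8 under the chiral complex (salen)Cr(SbF6), the aldehyde carbon being the future C20, and acidic work-up eliminates the amine to give the enone A7. In its favour: the absolute configuration comes from a catalyst, C9 and C10 are set together with their relation fixed by the enal geometry, and the chain with C13 is already in place. In convergence it is the equal of the chosen plan, and in setting C9 at the outset and in access to either enantiomeric series it is better. Against it here: A8 carries a β-substituent, whereas this catalysed cycloaddition is best established for α-substituted acroleins without one. A7 has its oxygen on C7, so a carbonyl transposition to C8 plus a methyl addition would be needed. C20 arrives as an aldehyde and must be reduced to a methyl group. Ring A is still open, and the C4–C5 bond must be formed onto the enone with the cis fusion. The chosen plan draws all ring carbons and the C17 methyl from 1 with the oxidation pattern already right, and is clearly shorter.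

Key step: step 6

Remarks on the chemistry:
- 28 is read from its SMILES as the 5,10-cis-fused labdane, (3S)-5-[(1R,2R,4aS,8aR)-2-hydroxy-2,5,5,8a-tetramethyldecahydronaphthalen-1-yl]-3-methylpentyl acetate. "α" means the face carrying H5 and C20.
- Labdane numbering is used for the ring carbons throughout, including the monocyclic intermediates.
- 11 and 12 were checked atom by atom against 1 and 28; both carry C20 and H5 on the same face and need no correction.
- The ester cleavage uses a silyl triflate in place of a strong protic acid, the enolate trap is the more reactive pyridyl triflimide, and O15 is a benzyl ether so that the C2 ketone can be removed in one step.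
- 1, 2 and 13 are assumed to be bought as single enantiomers where chiral.

## Route

Step 1
Reactants: 1 (R)-carvone; 2 tert-butyl bromoacetate
Product: 4 tert-butyl 2-[(1S,6R)-3-methyl-2-oxo-6-(prop-1-en-2-yl)cyclohex-3-en-1-yl]acetate, via lithium dienolate 3 (not isolated)
Conditions: LiN(iPr)2 (1.1 equiv), THF, −78 °C; then 2, −78 → −20 °C
Reagents that add atoms: none
Why: Kinetic α′-deprotonation of the enone gives the cross-conjugated dienolate 3, which is alkylated (SN2) by the activated α-bromo ester at the future C10, mainly trans to the isopropenyl group; this configuration is erased in step 2, so the isomer ratio is of no consequence.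

Step 2
Reactants: 4 tert-butyl 2-[(1S,6R)-3-methyl-2-oxo-6-(prop-1-en-2-yl)cyclohex-3-en-1-yl]acetate
Product: 6 tert-butyl 2-[(1R,6S)-1,3-dimethyl-2-oxo-6-(prop-1-en-2-yl)cyclohex-3-en-1-yl]acetate, via lithium enolate 5 (not isolated)
Conditions: LiN(SiMe3)2 (1.05 equiv), THF, −78 → −40 °C; MeI, DMPU, −78 → 0 °C
Reagents that add atoms: iodomethane, CI
Why: Enolate alkylation: the silylamide removes the only ketone α-hydrogen but is too weak a base to enolise the tert-butyl ester at a useful rate, and iodomethane enters the trigonal C10 anti to the neighbouring isopropenyl group. This sets quaternary C10 with C20 trans and the acetate arm cis to isopropenyl, that is C20 cis to H5.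

Step 3
Reactants: 6 tert-butyl 2-[(1R,6S)-1,3-dimethyl-2-oxo-6-(prop-1-en-2-yl)cyclohex-3-en-1-yl]acetate
Product: 8 tert-butyl 2-[(1R,6S)-1,3-dimethyl-6-(prop-1-en-2-yl)-2-(trifluoromethanesulfonyloxy)cyclohex-2-en-1-yl]acetate, via lithium enolate 7 (not isolated)
Conditions: LiBH(sBu)3 (1.1 equiv), THF, −78 °C; then N-(5-chloropyridin-2-yl)triflimide, −78 → 0 °C
Reagents that add atoms: N-(5-chloropyridin-2-yl)bis(trifluoromethanesulfonyl)imide, FC(F)(F)S(=O)(=O)N(c1ccc(Cl)cn1)S(=O)(=O)C(F)(F)F
Why: Conjugate hydride addition to the β-unsubstituted enone (1,2-attack is hindered by the adjacent quaternary carbon) gives the regiodefined enolate 7, and O-sulfonylation by the reactive pyridyl triflimide at low temperature should outrun acylation of the enolate by the ester arm. The tetrasubstituted C8=C9 enol triflate results and no stereocentre is formed.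

Step 4
Reactants: 8 tert-butyl 2-[(1R,6S)-1,3-dimethyl-6-(prop-1-en-2-yl)-2-(trifluoromethanesulfonyloxy)cyclohex-2-en-1-yl]acetate
Product: 10 2-[(1R,6S)-1,3-dimethyl-6-(prop-1-en-2-yl)-2-(trifluoromethanesulfonyloxy)cyclohex-2-en-1-yl]acetic acid, via silyl ester 9 (not isolated)
Conditions: Me3SiOTf (2 equiv), 2,6-lutidine (3 equiv), CH2Cl2, 0 °C → rt; aqueous KH2PO4 work-up
Reagents that add atoms: none
Why: Silyl-triflate cleavage of a tert-butyl ester: O-silylation, loss of the tert-butyl cation as isobutene under lutidine buffering, and hydrolysis of silyl ester 9 on work-up. It is chosen over CF3CO2H because a strong protic acid could protonate the isopropenyl group and let the cis carboxylic acid close a six-membered lactone onto C4.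

Step 5
Reactants: 10 2-[(1R,6S)-1,3-dimethyl-6-(prop-1-en-2-yl)-2-(trifluoromethanesulfonyloxy)cyclohex-2-en-1-yl]acetic acid
Product: 11 2-[(1R,6S)-1,3-dimethyl-6-(prop-1-en-2-yl)-2-(trifluoromethanesulfonyloxy)cyclohex-2-en-1-yl]acetyl chloride
Conditions: (COCl)2 (1.5 equiv), DMF (cat.), CH2Cl2, 0 °C, argon sweep; evaporate, use crude at once
Reagents that add atoms: oxalyl chloride, ClC(=O)C(Cl)=O
Why: Standard chlorination through the chloroiminium species; all by-products are gases, so the crude acid chloride can go straight into step 6, and the short exposure at 0 °C with gas removal limits HCl addition to the isopropenyl group.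

Step 6
Reactants: 11 2-[(1R,6S)-1,3-dimethyl-6-(prop-1-en-2-yl)-2-(trifluoromethanesulfonyloxy)cyclohex-2-en-1-yl]acetyl chloride
Product: 12 (4aS,8aR)-2,5,8a-trimethyl-7-oxo-3,4,4a,7,8,8a-hexahydronaphthalen-1-yl trifluoromethanesulfonate
Conditions: SnCl4 (1.2 equiv), CH2Cl2, −78 → 0 °C; cold aqueous NaHCO3
Reagents that add atoms: none
Why: SnCl4 takes chloride from 11 to give an acylium ion at C2, which is attacked by the terminal CH2 of the isopropenyl group (C3), so that the C2–C3 bond and ring A form and the charge arrives on tertiary C4; loss of a C3 proton, made acidic by the tin-bound carbonyl beside it, releases the conjugated C3=C4 enone as its SnCl4 complex, the thermodynamic sink. The closest known reaction type is the Lewis-acid-mediated intramolecular acylation of an alkene by an acid chloride to a cyclohexenone. Ring A closes in the 6-endo mode with respect to the alkene, which is the Markovnikov mode; the 5-exo alternative would need a primary cation. No stereocentre is created: C4 ends sp2, and C5 and C10 are carried over from 11, so the cis ring fusion is the one installed in step 2. The step needs chemoselectivity between two alkenes, secured by the triflyloxy group, which makes C8=C9 far too electron-poor to attack an acylium ion and would in any case lead to a strained small ring. It also needs the acyl arm and the alkene within reach, which the cis-1,2 arrangement on ring B (one axial, one equatorial) guarantees. Low temperature and a short reaction time are meant to keep the hydrogen on C5, which is γ to the new carbonyl, out of play.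

Step 7
Reactants: 13 methyl hydrogen (R)-3-methylglutarate
Product: 14 methyl (3R)-5-hydroxy-3-methylpentanoate
Conditions: BH3·SMe2 (1.1 equiv), THF, −10 °C → rt; MeOH quench; used directly
Reagents that add atoms: none
Why: Borane reduces a carboxylic acid through its acyloxyborane much faster than a methyl ester, so only the acid end (the future C15) becomes CH2OH; the stereocentre is untouched and the product is not stored, to avoid lactonisation.

Step 8
Reactants: 14 methyl (3R)-5-hydroxy-3-methylpentanoate
Product: 15 methyl (3R)-5-(benzyloxy)-3-methylpentanoate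
Conditions: benzyl 2,2,2-trichloroacetimidate (1.3 equiv), TfOH (5 mol %), CH2Cl2/cyclohexane, 0 °C → rt
Reagents that add atoms: benzyl 2,2,2-trichloroacetimidate, ClC(Cl)(Cl)C(=N)OCc1ccccc1
Why: Acid-catalysed O-benzylation with the imidate avoids an alkoxide, which would close the δ-lactone onto the ester; the benzyl ether is chosen because it survives every later step up to hydrogenolysis.

Step 9
Reactants: 15 methyl (3R)-5-(benzyloxy)-3-methylpentanoate
Product: 16 (3S)-5-(benzyloxy)-3-methylpentan-1-ol
Conditions: LiAlH4, Et2O, 0 °C
Reagents that add atoms: none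
Why: Hydride reduction of the ester end (the future C11) to the primary alcohol; the descriptor changes only because the priorities change.

Step 10
Reactants: 16 (3S)-5-(benzyloxy)-3-methylpentan-1-ol
Product: 17 benzyl (3R)-5-iodo-3-methylpentyl ether
Conditions: I2, PPh3, imidazole, CH2Cl2, 0 °C → rt
Reagents that add atoms: iodine, II
Why: Appel-type iodination of a primary alcohol through the alkoxyphosphonium ion with SN2 displacement by iodide; the stereocentre is two carbons away.

Step 11
Reactants: 12 (4aS,8aR)-2,5,8a-trimethyl-7-oxo-3,4,4a,7,8,8a-hexahydronaphthalen-1-yl trifluoromethanesulfonate; 17 benzyl (3R)-5-iodo-3-methylpentyl ether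
Product: 20 (4aS,8aR)-8-[(3S)-5-(benzyloxy)-3-methylpentyl]-4,7,8a-trimethyl-4a,5,6,8a-tetrahydronaphthalen-2(1H)-one, via alkyllithium 18 (not isolated), via lithium borate 19 (not isolated)
Conditions: 17 (1.5 equiv), tBuLi (3.0 equiv), Et2O, −78 °C; 9-methoxy-9-BBN, THF, −78 °C → rt; then 12, Pd(dppf)Cl2 (10 mol %), AsPh3 (10 mol %), K3PO4 (3 M aq), DMF, rt → 45 °C
Reagents that add atoms: none
Why: B-alkyl Suzuki–Miyaura coupling: iodine–lithium exchange and capture by the methoxyborane give borate 19, which transfers its primary alkyl group to the vinylpalladium formed by insertion of zerovalent palladium into the C9–OTf bond, and the wide-bite-angle dppf ligand favours reductive elimination over β-hydride loss. The enone and all stereocentres are spectators.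

Step 12
Reactants: 20 (4aS,8aR)-8-[(3S)-5-(benzyloxy)-3-methylpentyl]-4,7,8a-trimethyl-4a,5,6,8a-tetrahydronaphthalen-2(1H)-one
Product: 22 (4aS,8aR)-8-[(3S)-5-(benzyloxy)-3-methylpentyl]-4,4,7,8a-tetramethyl-3,4,4a,5,6,8a-hexahydronaphthalen-2(1H)-one, via silyl enol ether 21 (not isolated)
Conditions: Me2CuLi (from CuI and MeLi, 3 equiv), Me3SiCl (5 equiv), THF/Et2O, −78 → 0 °C; then 1 M HCl, THF, rt
Reagents that add atoms: lithium dimethylcuprate, [Li+].C[Cu-]C
Why: Silyl-chloride-accelerated conjugate addition of the cuprate to the β,β-disubstituted enone makes C4 the gem-dimethyl carbon (no stereocentre); the isolated tetrasubstituted alkene and the ether are inert, and dilute acid hydrolyses enol ether 21 to the ketone.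

Step 13
Reactants: 22 (4aS,8aR)-8-[(3S)-5-(benzyloxy)-3-methylpentyl]-4,4,7,8a-tetramethyl-3,4,4a,5,6,8a-hexahydronaphthalen-2(1H)-one
Product: 24 (4aR,8aS)-5-[(3S)-5-(benzyloxy)-3-methylpentyl]-1,1,4a,6-tetramethyl-1,2,3,4,4a,7,8,8a-octahydronaphthalene, via hydrazone 23 (not isolated)
Conditions: N2H4·H2O, KOH, diethylene glycol, 130 °C, then 200 °C with removal of water
Reagents that add atoms: none
Why: Wolff–Kishner reduction in its one-pot high-temperature form: the C2 ketone has CH2 groups on both sides and no α-stereocentre, and the benzyl ether and the unactivated tetrasubstituted alkene are stable to hot alkali.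

Step 14
Reactants: 24 (4aR,8aS)-5-[(3S)-5-(benzyloxy)-3-methylpentyl]-1,1,4a,6-tetramethyl-1,2,3,4,4a,7,8,8a-octahydronaphthalene
Product: 26 (1R,2R,4aS,8aR)-1-[(3S)-5-(benzyloxy)-3-methylpentyl]-2,5,5,8a-tetramethyldecahydronaphthalen-2-ol, via alkylborane 25 (not isolated)
Conditions: BH3·SMe2 (5 equiv), THF, 0 → 45 °C; then NaOH (3 M), H2O2 (30 %), 0 → 40 °C
Reagents that add atoms: hydrogen peroxide, OO
Why: Hydroboration–oxidation: boron should go to C8, the less encumbered end (C9 is flanked by quaternary C10), and the syn addition should occur on the convex α face, because in the cis-fused system ring A with its C4 gem-dimethyl group folds over the β face while C20 can lie near the alkene plane. Oxidation of the C–B bond with retention then places OH8 and H9 cis on the α face, which sets C8 and C9.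

Step 15
Reactants: 26 (1R,2R,4aS,8aR)-1-[(3S)-5-(benzyloxy)-3-methylpentyl]-2,5,5,8a-tetramethyldecahydronaphthalen-2-ol
Product: 27 (1R,2R,4aS,8aR)-1-[(3S)-5-hydroxy-3-methylpentyl]-2,5,5,8a-tetramethyldecahydronaphthalen-2-ol
Conditions: H2 (1 atm), Pd/C (10 %), EtOH, rt
Reagents that add atoms: none
Why: Neutral hydrogenolysis of the benzyl ether; no alkene remains and the tertiary alcohol is not benzylic or allylic, so nothing else can react.

Step 16
Reactants: 27 (1R,2R,4aS,8aR)-1-[(3S)-5-hydroxy-3-methylpentyl]-2,5,5,8a-tetramethyldecahydronaphthalen-2-ol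
Product: 28 (3S)-5-[(1R,2R,4aS,8aR)-2-hydroxy-2,5,5,8a-tetramethyldecahydronaphthalen-1-yl]-3-methylpentyl acetate
Conditions: Ac2O (1.5 equiv), pyridine, CH2Cl2, 0 °C → rt (no DMAP)
Reagents that add atoms: acetic anhydride, CC(=O)OC(C)=O
Why: Acylation of the primary hydroxyl; the hindered tertiary C8 hydroxyl should not react without a nucleophilic catalyst, and the basic medium cannot ionise it.

## Compound list

1 | (R)-carvone, (5R)-2-methyl-5-(prop-1-en-2-yl)cyclohex-2-en-1-one | CC(=C)[C@H]1CC(=O)C(C)=CC1 | starting material
2 | tert-butyl bromoacetate | CC(C)(C)OC(=O)CBr | starting material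
3 | lithium (3R)-6-methyl-3-(prop-1-en-2-yl)cyclohexa-1,5-dien-1-olate (kinetic dienolate of 1) | CC(=C)[C@@H]1CC=C(C)C([O-])=C1.[Li+] | intermediate
4 | tert-butyl 2-[(1S,6R)-3-methyl-2-oxo-6-(prop-1-en-2-yl)cyclohex-3-en-1-yl]acetate (acetate arm trans to isopropenyl) | CC(C)(C)OC(=O)C[C@H]1[C@H](C(C)=C)CC=C(C)C1=O | intermediate
5 | lithium (3S)-2-(2-tert-butoxy-2-oxoethyl)-6-methyl-3-(prop-1-en-2-yl)cyclohexa-1,5-dien-1-olate | CC(C)(C)OC(=O)CC1=C([O-])C(C)=CC[C@H]1C(C)=C.[Li+] | intermediate
6 | tert-butyl 2-[(1R,6S)-1,3-dimethyl-2-oxo-6-(prop-1-en-2-yl)cyclohex-3-en-1-yl]acetate (methyl trans, acetate arm cis to isopropenyl) | CC(C)(C)OC(=O)C[C@]1(C)[C@H](C(C)=C)CC=C(C)C1=O | intermediate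
7 | lithium (5S,6R)-6-(2-tert-butoxy-2-oxoethyl)-2,6-dimethyl-5-(prop-1-en-2-yl)cyclohex-1-en-1-olate | CC(C)(C)OC(=O)C[C@]1(C)[C@H](C(C)=C)CCC(C)=C1[O-].[Li+] | intermediate
8 | tert-butyl 2-[(1R,6S)-1,3-dimethyl-6-(prop-1-en-2-yl)-2-(trifluoromethanesulfonyloxy)cyclohex-2-en-1-yl]acetate | CC(C)(C)OC(=O)C[C@]1(C)[C@H](C(C)=C)CCC(C)=C1OS(=O)(=O)C(F)(F)F | intermediate
9 | trimethylsilyl 2-[(1R,6S)-1,3-dimethyl-6-(prop-1-en-2-yl)-2-(trifluoromethanesulfonyloxy)cyclohex-2-en-1-yl]acetate | C[Si](C)(C)OC(=O)C[C@]1(C)[C@H](C(C)=C)CCC(C)=C1OS(=O)(=O)C(F)(F)F | intermediate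
10 | 2-[(1R,6S)-1,3-dimethyl-6-(prop-1-en-2-yl)-2-(trifluoromethanesulfonyloxy)cyclohex-2-en-1-yl]acetic acid | OC(=O)C[C@]1(C)[C@H](C(C)=C)CCC(C)=C1OS(=O)(=O)C(F)(F)F | intermediate
11 | 2-[(1R,6S)-1,3-dimethyl-6-(prop-1-en-2-yl)-2-(trifluoromethanesulfonyloxy)cyclohex-2-en-1-yl]acetyl chloride | ClC(=O)C[C@]1(C)[C@H](C(C)=C)CCC(C)=C1OS(=O)(=O)C(F)(F)F | intermediate
12 | (4aS,8aR)-2,5,8a-trimethyl-7-oxo-3,4,4a,7,8,8a-hexahydronaphthalen-1-yl trifluoromethanesulfonate (cis-fused; C2 ketone, C3=C4, C9 triflate) | O=C1C[C@]2(C)[C@@H](CCC(C)=C2OS(=O)(=O)C(F)(F)F)C(C)=C1 | intermediate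
13 | methyl hydrogen (R)-3-methylglutarate, (3R)-5-methoxy-3-methyl-5-oxopentanoic acid | OC(=O)C[C@@H](C)CC(=O)OC | starting material
14 | methyl (3R)-5-hydroxy-3-methylpentanoate | OCC[C@@H](C)CC(=O)OC | intermediate
15 | methyl (3R)-5-(benzyloxy)-3-methylpentanoate | c1ccccc1COCC[C@@H](C)CC(=O)OC | intermediate
16 | (3S)-5-(benzyloxy)-3-methylpentan-1-ol | c1ccccc1COCC[C@@H](C)CCO | intermediate
17 | benzyl (3R)-5-iodo-3-methylpentyl ether | c1ccccc1COCC[C@@H](C)CCI | intermediate
18 | [(3S)-5-(benzyloxy)-3-methylpentyl]lithium | [Li]CC[C@H](C)CCOCc1ccccc1 | intermediate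
19 | lithium 9-[(3S)-5-(benzyloxy)-3-methylpentyl]-9-methoxy-9-borabicyclo[3.3.1]nonane ate complex | [Li+].CO[B-]1(CC[C@H](C)CCOCc3ccccc3)C2CCCC1CCC2 | intermediate
20 | (4aS,8aR)-8-[(3S)-5-(benzyloxy)-3-methylpentyl]-4,7,8a-trimethyl-4a,5,6,8a-tetrahydronaphthalen-2(1H)-one | O=C1C[C@]2(C)[C@@H](CCC(C)=C2CC[C@H](C)CCOCc3ccccc3)C(C)=C1 | intermediate
21 | {[(4aS,8aR)-8-[(3S)-5-(benzyloxy)-3-methylpentyl]-4,4,7,8a-tetramethyl-1,4,4a,5,6,8a-hexahydronaphthalen-2-yl]oxy}trimethylsilane | C[Si](C)(C)OC1=CC(C)(C)[C@@H]2CCC(C)=C(CC[C@H](C)CCOCc3ccccc3)[C@]2(C)C1 | intermediate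
22 | (4aS,8aR)-8-[(3S)-5-(benzyloxy)-3-methylpentyl]-4,4,7,8a-tetramethyl-3,4,4a,5,6,8a-hexahydronaphthalen-2(1H)-one | O=C1C[C@]2(C)[C@@H](CCC(C)=C2CC[C@H](C)CCOCc3ccccc3)C(C)(C)C1 | intermediate
23 | hydrazone of 22 at C2 | NN=C1C[C@]2(C)[C@@H](CCC(C)=C2CC[C@H](C)CCOCc3ccccc3)C(C)(C)C1 | intermediate
24 | (4aR,8aS)-5-[(3S)-5-(benzyloxy)-3-methylpentyl]-1,1,4a,6-tetramethyl-1,2,3,4,4a,7,8,8a-octahydronaphthalene (cis-fused, C8=C9) | CC1=C(CC[C@H](C)CCOCc2ccccc2)[C@]3(C)CCCC(C)(C)[C@@H]3CC1 | intermediate
25 | C8 monoalkylborane of 24 (BH2 on C8 and new H on C9, both α) | c1ccccc1COCC[C@@H](C)CC[C@@H]1[C@]2(C)CCCC(C)(C)[C@@H]2CC[C@@]1(C)B | intermediate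
26 | (1R,2R,4aS,8aR)-1-[(3S)-5-(benzyloxy)-3-methylpentyl]-2,5,5,8a-tetramethyldecahydronaphthalen-2-ol | c1ccccc1COCC[C@@H](C)CC[C@@H]1[C@]2(C)CCCC(C)(C)[C@@H]2CC[C@@]1(C)O | intermediate
27 | (1R,2R,4aS,8aR)-1-[(3S)-5-hydroxy-3-methylpentyl]-2,5,5,8a-tetramethyldecahydronaphthalen-2-ol | OCC[C@@H](C)CC[C@@H]1[C@]2(C)CCCC(C)(C)[C@@H]2CC[C@@]1(C)O | intermediate
28 | (3S)-5-[(1R,2R,4aS,8aR)-2-hydroxy-2,5,5,8a-tetramethyldecahydronaphthalen-1-yl]-3-methylpentyl acetate | CC(=O)OCC[C@@H](C)CC[C@@H]1[C@]2(C)CCCC(C)(C)[C@@H]2CC[C@@]1(C)O | target

## Step count and least certain steps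

Total step count: 16. Longest linear sequence: 12 steps (steps 1–6 and 11–16, from 1 to 28). The chain branch from 13 contributes steps 7–10 and joins at step 11.

Step 6 (key step). The most likely failure is an unwanted fate of the C4 cation: capture by chloride, or proton loss from the C4 methyl group or from C5 in place of C3. Loss from C5 would erase the ring-fusion stereocentre. Addition of HCl to the isopropenyl group during step 5 would also remove the nucleophile before ionisation. The fallback forms the same C2–C3 bond without a free cation. It sets out from 8 and comes back at 12. The tert-butyl ester of 8 would be reduced with iBu2AlH at −78 °C to the aldehyde F1. Me2AlCl would then promote an intramolecular carbonyl-ene reaction in which the aldehyde adds to the isopropenyl CH2 and takes its hydrogen from the isopropenyl methyl group, giving the homoallylic alcohol F2 with an exocyclic C4 methylene; C5–H is never at risk. Dess–Martin oxidation would give the β,γ-unsaturated ketone F3, and DBU would move the double bond into conjugation through the C3 dienolate to give 12.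

Step 14. The alkene is tetrasubstituted and flanked by quaternary C10, so addition may be slow. Forcing conditions invite migration of boron, and attack on the β face would give the 8,9-bis-epimer. The fallback separates the two bond formations and sets out from 24, coming back at 26. A singlet-oxygen ene reaction (O2, light, tetraphenylporphyrin) should place oxygen on C8 and abstract an allylic hydrogen from C11, the CH2 geminal to the bulky C10, giving the allylic hydroperoxide F4. PPh3 would reduce it to the tertiary allylic alcohol F5. Hydroxyl-directed hydrogenation of the C9=C11 bond with [Ir(cod)(PCy3)(py)]PF6 would then deliver hydrogen to C9 on the face of the C8 hydroxyl, giving 26. The syn relation is enforced by coordination, and only the face of oxygen delivery, by a very small reagent, still rests on the substrate.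

Step 11. Transmetalation to a vinylpalladium that is tetrasubstituted and next to a quaternary carbon may be slow. Hydrolysis of the triflate by the aqueous base, or β-hydride elimination and protodeboronation of the alkyl partner, could then take over. The fallback sets out from 17 (with 12 as partner) and comes back at 20. Zinc insertion (Zn dust, LiCl, THF) would give the alkylzinc iodide F6, and a Negishi coupling with 12 under Pd(dppf)Cl2 in THF/NMP would form the C9–C11 bond without water or base.

Step 2. Deprotonation next to the ester, or proton transfer to the extended dienolate, would send the methyl group to the wrong carbon. The fallback removes the competing acidity; it sets out from 4 and comes back at 6. Me3SiOTf/2,6-lutidine would cleave the ester of 4 through the silyl ester F7 to the keto acid F8. LiN(iPr)2 (2.2 equiv) would form the carboxylate–enolate dianion F9, in which the hydrogens next to the carboxylate no longer compete. Iodomethane (1 equiv) would alkylate the enolate carbon anti to the isopropenyl group to give the keto acid F10, and Boc2O, DMAP and tBuOH would restore the tert-butyl ester to give 6.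

## Further compounds

F1 | step 6 | (5S,6R)-2,6-dimethyl-6-(2-oxoethyl)-5-(prop-1-en-2-yl)cyclohex-1-en-1-yl trifluoromethanesulfonate | O=CC[C@]1(C)[C@H](C(C)=C)CCC(C)=C1OS(=O)(=O)C(F)(F)F
F2 | step 6 | (4aS,8aR)-7-hydroxy-2,8a-dimethyl-5-methylidene-3,4,4a,5,6,7,8,8a-octahydronaphthalen-1-yl trifluoromethanesulfonate (carbinol centre C2 of the labdane numbering left open, removed in the next operation) | OC1C[C@]2(C)[C@@H](CCC(C)=C2OS(=O)(=O)C(F)(F)F)C(=C)C1
F3 | step 6 | (4aS,8aR)-2,8a-dimethyl-5-methylidene-7-oxo-3,4,4a,5,6,7,8,8a-octahydronaphthalen-1-yl trifluoromethanesulfonate | O=C1C[C@]2(C)[C@@H](CCC(C)=C2OS(=O)(=O)C(F)(F)F)C(=C)C1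
F4 | step 14 | (2R,4aS,8aR)-1-[(3S)-5-(benzyloxy)-3-methylpentylidene]-2,5,5,8a-tetramethyldecahydronaphthalen-2-yl hydroperoxide (C9=C11 geometry left open, removed by hydrogenation) | c1ccccc1COCC[C@@H](C)CC=C1[C@]2(C)CCCC(C)(C)[C@@H]2CC[C@@]1(C)OO
F5 | step 14 | (2R,4aS,8aR)-1-[(3S)-5-(benzyloxy)-3-methylpentylidene]-2,5,5,8a-tetramethyldecahydronaphthalen-2-ol (C9=C11 geometry left open) | c1ccccc1COCC[C@@H](C)CC=C1[C@]2(C)CCCC(C)(C)[C@@H]2CC[C@@]1(C)O
F6 | step 11 | [(3R)-5-(benzyloxy)-3-methylpentyl]zinc iodide | I[Zn]CC[C@H](C)CCOCc1ccccc1
F7 | step 2 | trimethylsilyl 2-[(1S,6R)-3-methyl-2-oxo-6-(prop-1-en-2-yl)cyclohex-3-en-1-yl]acetate | C[Si](C)(C)OC(=O)C[C@H]1[C@H](C(C)=C)CC=C(C)C1=O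
F8 | step 2 | 2-[(1S,6R)-3-methyl-2-oxo-6-(prop-1-en-2-yl)cyclohex-3-en-1-yl]acetic acid | OC(=O)C[C@H]1[C@H](C(C)=C)CC=C(C)C1=O
F9 | step 2 | dilithium carboxylate–dienolate of F8 | [Li+].[Li+].[O-]C(=O)CC1=C([O-])C(C)=CC[C@H]1C(C)=C
F10 | step 2 | 2-[(1R,6S)-1,3-dimethyl-2-oxo-6-(prop-1-en-2-yl)cyclohex-3-en-1-yl]acetic acid | OC(=O)C[C@]1(C)[C@H](C(C)=C)CC=C(C)C1=O
A1 | alternative 1 | cis-fused bicyclic C7 trimethylsilyl enol ether (C7=C8) with C1=C2 alkene and the silyl-protected chain on C9 | CC(C)(C)[Si](C)(C)OCC[C@@H](C)CC[C@@H]1[C@]2(C)C=CCC(C)(C)[C@@H]2CC(O[Si](C)(C)C)=C1C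
A2 | alternative 1 | 5,8,8-trimethylbicyclo[2.2.2]oct-5-en-2-ol carrying the (E)-alkenyl chain on the carbinol carbon, syn to the ring alkene | O[C@@]1(/C(C)=C/CC[C@H](C)CCO[Si](C)(C)C(C)(C)C)C[C@H]2C(C)(C)C[C@@H]1C=C2C
A3 | alternative 1 | 5,8,8-trimethylbicyclo[2.2.2]oct-5-en-2-one, single enantiomer | O=C1C[C@H]2C(C)(C)C[C@@H]1C=C2C
A4 | alternative 1 | [(2Z,6S)-8-(tert-butyldimethylsilyloxy)-6-methyloct-2-en-2-yl]lithium | [Li]/C(C)=C/CC[C@H](C)CCO[Si](C)(C)C(C)(C)C
A5 | alternative 2 | tricyclic cyclopropyl ketone (C8 ketone, cyclopropane C1–C9–C10) | O=C1CC[C@H]2C(C)(C)CC[C@H]3[C@@H]1[C@@]23C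
A6 | alternative 2 | 1-diazo-4-[(1S)-2,6,6-trimethylcyclohex-2-en-1-yl]butan-2-one | [N-]=[N+]=CC(=O)CC[C@H]1C(C)(C)CCC=C1C
A7 | alternative 3 | 4,4,5-trisubstituted cyclohex-2-enone (ring B, C20 as aldehyde, prenyl-type arm and chain in place) | CC(C)(C)[Si](C)(C)OCC[C@@H](C)CC[C@@H]1[C@](C=O)(CCC=C(C)C)C=CC(=O)C1
A8 | alternative 3 | (2E,5S)-7-(tert-butyldimethylsilyloxy)-5-methyl-2-(4-methylpent-3-en-1-yl)hept-2-enal | O=C/C(CCC=C(C)C)=C/CC[C@H](C)CCO[Si](C)(C)C(C)(C)C
A9 | alternative 3 | (E)-3-(tert-butyldimethylsilyloxy)-N,N-dimethylbuta-1,3-dien-1-amine | CN(C)/C=C/C(=C)O[Si](C)(C)C(C)(C)C
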